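**Plan**
- Retrosynthetic cuts, in order: the acid is traced back to a primary alcohol; O2–C3 (a C5 hydroperoxide opens an oxetane); O1–C5 (radical peroxidation of a C5 methylidene); C1–C2 (ring expansion of an epoxide); C4–C5 (alkenyl–copper opening of a C2–C4 epoxide); C13=C14 (Wittig); the C7–CH3 and C11–CH3 bonds; C6=C7 and C11=C12 (double Wittig on glutaraldehyde).
- Enabling feature: C7 and C11 with their methyl groups are exchanged by a local twofold axis through C9. C5–C13 is therefore a (3R,7R)-3,7-dimethylnonanedioic acid unit, and both methyl groups can be installed in one operation from a symmetric dienedithioate.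
- Forward order: the acyclic C5–C13 chain is made first, methylated at both ends, extended at C13 by the phenethyl unit and converted at C5 into a methyl ketone. It is then joined through C4–C5 to a three-carbon epoxide. The only ring, the 1,2-dioxolane, closes in the penultimate step.
- Stereochemistry: C7 and C11 come from the ligand in the two-directional copper-catalysed methylation. C3 comes from (R)-2-methylglycidol, through two epoxide/oxetane relocations that never break the quaternary C–O bond and one inversion in the ring closure. C5 is formed without control in the radical peroxidation and is secured by separating the cis/trans-dimethyl dioxolane epimers.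

Key step: step 4

Assumption: (R,S)-Josiphos, i.e. (R)-1-[(SP)-2-(diphenylphosphino)ferrocenyl]ethyldicyclohexylphosphine, is taken as the enantiomer whose CuBr complex adds methyl to (E)-β-alkyl enethioates to give the (R)-3-methyl thioester; if the sense were opposite, the (S,R)-ligand would be used with nothing else changed.

Atom numbers C1–C15 are those of the target acid (C1 = CO2H, C3 and C5 = ring carbons).

**Step 1**
Reactants: 1 bromoacetyl bromide; 2 ethanethiol
Product: 3 S-ethyl 2-bromoethanethioate
Conditions: pyridine (1 equiv), CH2Cl2, −10 → 0 °C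
Reagents that add atoms: none
Why: Thiol S-acylation (nucleophilic acyl substitution) at the acyl bromide is much faster than SN2 displacement of the α-bromide when one equivalent of thiol is added cold with a weak amine base.

**Step 2**
Reactants: 3 S-ethyl 2-bromoethanethioate
Product: 5 S-ethyl 2-(triphenyl-λ5-phosphanylidene)ethanethioate, via phosphonium bromide 4 (not isolated)
Conditions: PPh3, toluene, rt; then aq Na2CO3, CH2Cl2, rt
Reagents that add atoms: triphenylphosphine, c1ccc(cc1)P(c1ccccc1)c1ccccc1
Why: SN2 quaternisation of triphenylphosphine by the α-bromo thioester gives the phosphonium salt, whose acidic α-proton is removed by aqueous carbonate to leave the stabilised Wittig ylide.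

**Step 3**
Reactants: 5 S-ethyl 2-(triphenyl-λ5-phosphanylidene)ethanethioate; 6 glutaraldehyde
Product: 7 bis(S-ethyl) (2E,7E)-nona-2,7-dienebis(thioate)
Conditions: 5 (2.2 equiv), 6 (freed from its aqueous solution by extraction into CH2Cl2 and drying), CH2Cl2, reflux
Reagents that add atoms: none
Why: Twofold Wittig olefination with a carbonyl-stabilised ylide is E-selective at both aldehyde termini and brings in both thioester groups.

**Step 4**
Reactants: 7 bis(S-ethyl) (2E,7E)-nona-2,7-dienebis(thioate)
Product: 9 bis(S-ethyl) (3R,7R)-3,7-dimethylnonanebis(thioate), via bis(bromomagnesium) thioenolate 8 (not isolated)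
Conditions: MeMgBr (3 equiv), CuBr·SMe2 (10 mol%), (R,S)-Josiphos (12 mol%), t-BuOMe, −75 °C, slow addition of 7; MeOH quench at −75 °C
Reagents that add atoms: methylmagnesium bromide, C[Mg]Br
Why: The Cu(I)–Josiphos complex is methylated by the Grignard reagent, binds the (E)-enethioate as a π-complex, forms a Cu(III) σ-species at the β-carbon and releases the C–CH3 bond by reductive elimination, leaving a bromomagnesium thioenolate that is protonated on quench; this happens once at each terminus. The closest known reaction is the copper/ferrocenyl-diphosphine-catalysed asymmetric conjugate addition of methylmagnesium bromide to α,β-unsaturated thioesters. No ring closes; two C–C bonds and two stereocentres (C3 and C7 of 9, C7 and C11 of the target) are formed. Each centre is set by the chiral ligand alone, since the three-carbon spacer transmits no bias, so both additions occur in the same sense and give the C2-symmetric (3R,7R) isomer, a mismatched event ending in the meso isomer and not in the enantiomer. The step needs 1,4- over 1,2-addition, secured by the thioester acceptor at −75 °C, and it needs methyl transfer to the second enethioate to outrun 6-exo Michael closure of the first thioenolate onto it, secured by the low temperature, the weakly coordinating ether in which the aggregated bromomagnesium thioenolate is a poor Michael donor, excess Grignard reagent with a raised catalyst loading, slow addition of 7 and the cold quench.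

**Step 5**
Reactants: 9 bis(S-ethyl) (3R,7R)-3,7-dimethylnonanebis(thioate)
Product: 10 S-ethyl (3R,7R)-3,7-dimethyl-9-oxononanethioate
Conditions: Et3SiH (1.0–1.1 equiv), 10% Pd/C, acetone, rt
Reagents that add atoms: none
Why: Fukuyama reduction (Pd-catalysed hydrosilane reduction of a thioester to the aldehyde) with a limiting amount of silane acts on either of the two homotopic thioesters to give one mono-aldehyde, unreacted 9 being recovered and resubmitted.

**Step 6**
Reactants: 10 S-ethyl (3R,7R)-3,7-dimethyl-9-oxononanethioate; 11 (2-phenylethyl)triphenylphosphonium bromide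
Product: 13 S-ethyl (3R,7R,9Z)-3,7-dimethyl-11-phenylundec-9-enethioate, via ylide 12 (not isolated)
Conditions: 11, NaHMDS, THF, 0 °C; then 10, −78 °C → rt
Reagents that add atoms: none
Why: Wittig olefination with a non-stabilised ylide at −78 °C consumes the aldehyde much faster than the ylide can attack the thioester, and the mainly Z geometry is irrelevant because the alkene is hydrogenated later.

**Step 7**
Reactants: 13 S-ethyl (3R,7R,9Z)-3,7-dimethyl-11-phenylundec-9-enethioate
Product: 14 (4R,8R,10Z)-4,8-dimethyl-12-phenyldodec-10-en-2-one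
Conditions: Me2CuLi (from MeLi and CuI), Et2O, −78 °C
Reagents that add atoms: lithium dimethylcuprate, [Li+].C[Cu-]C
Why: Acyl substitution of a thioester by a lithium dialkylcuprate stops at the ketone because the cuprate does not add to the ketone at low temperature, and neither the isolated alkene nor the non-epimerisable β-stereocentre is touched.

**Step 8**
Reactants: 14 (4R,8R,10Z)-4,8-dimethyl-12-phenyldodec-10-en-2-one
Product: 15 (4R,8S)-4,8-dimethyl-12-phenyldodecan-2-one
Conditions: H2 (1 atm), 10% Pd/C, EtOAc, rt
Reagents that add atoms: none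
Why: Heterogeneous catalytic hydrogenation saturates the disubstituted alkene at 1 atm without reducing the ketone or the arene, and it is placed after removal of the sulfur group that would slow the catalyst (the change of the C8 descriptor from R to S is a priority effect only).

**Step 9**
Reactants: 15 (4R,8S)-4,8-dimethyl-12-phenyldodecan-2-one; 16 2,4,6-tri(propan-2-yl)benzenesulfonohydrazide
Product: 17 N'-[(2E,4R,8S)-4,8-dimethyl-12-phenyldodecan-2-ylidene]-2,4,6-tri(propan-2-yl)benzenesulfonohydrazide
Conditions: cat HCl, MeCN, rt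
Reagents that add atoms: none
Why: Acid-catalysed hydrazone condensation gives the trisylhydrazone with the sulfonamide syn to the methyl group, the arrangement needed for regioselective Shapiro metalation.

**Step 10**
Reactants: 18 [(2R)-2-methyloxiran-2-yl]methanol
Product: 19 [(2S)-2-methyloxiran-2-yl]methyl 4-methylbenzenesulfonate
Conditions: TsCl, Et3N, cat DMAP, CH2Cl2, 0 °C
Reagents that add atoms: 4-methylbenzenesulfonyl chloride, Cc1ccc(cc1)S(Cl)(=O)=O
Why: O-Sulfonylation of the primary alcohol leaves the quaternary stereocentre untouched, the change of descriptor from R to S being a priority effect only.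

**Step 11**
Reactants: 17 N'-[(2E,4R,8S)-4,8-dimethyl-12-phenyldodecan-2-ylidene]-2,4,6-tri(propan-2-yl)benzenesulfonohydrazide; 19 [(2S)-2-methyloxiran-2-yl]methyl 4-methylbenzenesulfonate
Product: 23 (2S)-2-[(4R,8S)-4,8-dimethyl-2-methylidene-12-phenyldodecyl]-2-methyloxirane, via vinyllithium 20 (not isolated), via vinylmagnesium bromide 21 (not isolated), via tosyloxy alcohol 22 (not isolated)
Conditions: n-BuLi (2.1 equiv), THF, −78 → 0 °C; MgBr2·OEt2, −78 °C; CuI (10 mol%), 19, −40 → 0 °C; then K2CO3, MeOH, rt
Reagents that add atoms: none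
Why: The Shapiro reaction (syn-directed deprotonation at the methyl group, then loss of sulfinate and N2) gives the 2-metallo-1-alkene, which after Li→Mg exchange opens the epoxide of 19 under Cu(I) catalysis at its unsubstituted CH2 in preference to the neopentyl-like CH2OTs, and the tertiary alkoxide then displaces the tosylate, so that the epoxide is relocated without breaking the quaternary C–O bond and C3 keeps the configuration brought in by 18.

**Step 12**
Reactants: 23 (2S)-2-[(4R,8S)-4,8-dimethyl-2-methylidene-12-phenyldodecyl]-2-methyloxirane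
Product: 24 (2S)-2-[(4R,8S)-4,8-dimethyl-2-methylidene-12-phenyldodecyl]-2-methyloxetane
Conditions: Me3S(O)I (3 equiv), KOt-Bu (3 equiv), t-BuOH, 50 °C
Reagents that add atoms: trimethylsulfoxonium iodide, C[S+](C)(C)=O.[I-]
Why: In this Corey–Chaykovsky-type ring expansion dimethylsulfoxonium methylide opens the epoxide at its CH2 and the alkoxide closes 4-exo-tet with loss of DMSO, so the C3–O bond is never broken and the configuration is retained in the 2,2-disubstituted oxetane, whose new CH2 is C1.

**Step 13**
Reactants: 24 (2S)-2-[(4R,8S)-4,8-dimethyl-2-methylidene-12-phenyldodecyl]-2-methyloxetane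
Product: 25 triethyl({(2RS,4R,8S)-2,4,8-trimethyl-1-[(2R)-2-methyloxetan-2-yl]-12-phenyldodecan-2-yl}peroxy)silane
Conditions: Co(acac)2 (10 mol%), O2 (1 atm), Et3SiH (2 equiv), EtOH, rt
Reagents that add atoms: dioxygen, O=O; triethylsilane, CC[SiH](CC)CC
Why: In the Mukaiyama–Isayama peroxidation a cobalt hydride transfers H to the methylidene carbon, the tertiary C5 radical captures O2 and the peroxyl is silylated, giving the Markovnikov silyl peroxide with the oxetane untouched; the planar radical is trapped from both faces, so both C5 epimers are expected in similar amounts (the oxetane descriptor changes from S to R by priority only).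

**Step 14**
Reactants: 25 triethyl({(2RS,4R,8S)-2,4,8-trimethyl-1-[(2R)-2-methyloxetan-2-yl]-12-phenyldodecan-2-yl}peroxy)silane
Product: 27 2-{(3S,5R)-5-[(2R,6S)-2,6-dimethyl-10-phenyldecyl]-3,5-dimethyl-1,2-dioxolan-3-yl}ethan-1-ol, via hydroperoxide 26 (not isolated)
Conditions: HF·pyridine, THF, 0 °C; then Yb(OTf)3 (10 mol%), CH2Cl2, 0 °C → rt; chromatographic removal of the (3S,5S) epimer
Reagents that add atoms: none
Why: Desilylation frees the tertiary hydroperoxide, which on Lewis-acid activation of the oxetane attacks its quaternary carbon 5-exo-tet with inversion (intramolecular alkylation of a hydroperoxide by an oxetane) and so sets C3; the two C5 epimers thereby become cis- and trans-dimethyl dioxolanes, which differ as ring diastereomers and are separated on silica, the cis-dimethyl isomer 27 being kept.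

**Step 15**
Reactants: 27 2-{(3S,5R)-5-[(2R,6S)-2,6-dimethyl-10-phenyldecyl]-3,5-dimethyl-1,2-dioxolan-3-yl}ethan-1-ol
Product: 28 2-{(3R,5R)-5-[(2R,6S)-2,6-dimethyl-10-phenyldecyl]-3,5-dimethyl-1,2-dioxolan-3-yl}acetic acid
Conditions: TEMPO (20 mol%), PhI(OAc)2 (2.2 equiv), MeCN/H2O 1:1, rt
Reagents that add atoms: water, O
Why: TEMPO/PhI(OAc)2 oxidation takes the primary alcohol through the aldehyde hydrate to the acid under neutral, metal-free conditions that leave the fully substituted peroxide, the benzylic positions and all stereocentres intact (the C3 descriptor changes from S to R by priority only).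

**Compound list**
1 | bromoacetyl bromide | BrCC(Br)=O | starting material
2 | ethanethiol | CCS | starting material
3 | S-ethyl 2-bromoethanethioate | CCSC(=O)CBr | intermediate
4 | [2-(ethylsulfanyl)-2-oxoethyl]triphenylphosphonium bromide (not isolated) | CCSC(=O)C[P+](c1ccccc1)(c1ccccc1)c1ccccc1.[Br-] | intermediate
5 | S-ethyl 2-(triphenyl-λ5-phosphanylidene)ethanethioate | CCSC(=O)C=P(c1ccccc1)(c1ccccc1)c1ccccc1 | intermediate
6 | glutaraldehyde | O=CCCCC=O | starting material
7 | bis(S-ethyl) (2E,7E)-nona-2,7-dienebis(thioate) | CCSC(=O)/C=C/CCC/C=C/C(=O)SCC | intermediate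
8 | bis(bromomagnesium) thioenolate of 9 (not isolated) | CCSC(O[Mg]Br)=C[C@H](C)CCC[C@@H](C)C=C(O[Mg]Br)SCC | intermediate
9 | bis(S-ethyl) (3R,7R)-3,7-dimethylnonanebis(thioate) | CCSC(=O)C[C@H](C)CCC[C@@H](C)CC(=O)SCC | intermediate
10 | S-ethyl (3R,7R)-3,7-dimethyl-9-oxononanethioate | CCSC(=O)C[C@H](C)CCC[C@@H](C)CC=O | intermediate
11 | (2-phenylethyl)triphenylphosphonium bromide | [Br-].C(Cc1ccccc1)[P+](c1ccccc1)(c1ccccc1)c1ccccc1 | starting material
12 | triphenyl(2-phenylethylidene)-λ5-phosphane (not isolated) | C(Cc1ccccc1)=P(c1ccccc1)(c1ccccc1)c1ccccc1 | intermediate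
13 | S-ethyl (3R,7R,9Z)-3,7-dimethyl-11-phenylundec-9-enethioate | CCSC(=O)C[C@H](C)CCC[C@@H](C)C/C=C\Cc1ccccc1 | intermediate
14 | (4R,8R,10Z)-4,8-dimethyl-12-phenyldodec-10-en-2-one | CC(=O)C[C@H](C)CCC[C@@H](C)C/C=C\Cc1ccccc1 | intermediate
15 | (4R,8S)-4,8-dimethyl-12-phenyldodecan-2-one | CC(=O)C[C@H](C)CCC[C@@H](C)CCCCc1ccccc1 | intermediate
16 | 2,4,6-tri(propan-2-yl)benzenesulfonohydrazide | CC(C)c1cc(C(C)C)c(c(c1)C(C)C)S(=O)(=O)NN | starting material
17 | N'-[(2E,4R,8S)-4,8-dimethyl-12-phenyldodecan-2-ylidene]-2,4,6-tri(propan-2-yl)benzenesulfonohydrazide | C/C(C[C@H](C)CCC[C@@H](C)CCCCc1ccccc1)=N\NS(=O)(=O)c1c(cc(cc1C(C)C)C(C)C)C(C)C | intermediate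
18 | [(2R)-2-methyloxiran-2-yl]methanol, (R)-2-methylglycidol | C[C@@]1(CO)CO1 | starting material
19 | [(2S)-2-methyloxiran-2-yl]methyl 4-methylbenzenesulfonate | C[C@@]1(COS(=O)(=O)c2ccc(C)cc2)CO1 | intermediate
20 | [(4R,8S)-4,8-dimethyl-12-phenyldodec-1-en-2-yl]lithium (not isolated) | [Li]C(=C)C[C@H](C)CCC[C@@H](C)CCCCc1ccccc1 | intermediate
21 | bromo[(4R,8S)-4,8-dimethyl-12-phenyldodec-1-en-2-yl]magnesium (not isolated) | Br[Mg]C(=C)C[C@H](C)CCC[C@@H](C)CCCCc1ccccc1 | intermediate
22 | (2S,6R,10S)-2-hydroxy-2,6,10-trimethyl-4-methylidene-14-phenyltetradecyl 4-methylbenzenesulfonate (not isolated) | C=C(C[C@H](C)CCC[C@@H](C)CCCCc1ccccc1)C[C@](C)(O)COS(=O)(=O)c1ccc(C)cc1 | intermediate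
23 | (2S)-2-[(4R,8S)-4,8-dimethyl-2-methylidene-12-phenyldodecyl]-2-methyloxirane | C=C(C[C@H](C)CCC[C@@H](C)CCCCc1ccccc1)C[C@@]1(C)CO1 | intermediate
24 | (2S)-2-[(4R,8S)-4,8-dimethyl-2-methylidene-12-phenyldodecyl]-2-methyloxetane | C=C(C[C@H](C)CCC[C@@H](C)CCCCc1ccccc1)C[C@@]1(C)CCO1 | intermediate
25 | triethyl({(2RS,4R,8S)-2,4,8-trimethyl-1-[(2R)-2-methyloxetan-2-yl]-12-phenyldodecan-2-yl}peroxy)silane, both epimers at the peroxy carbon | CC(C[C@H](C)CCC[C@@H](C)CCCCc1ccccc1)(OO[Si](CC)(CC)CC)C[C@@]1(C)CCO1 | intermediate
26 | (2R)-2-[(2RS,4R,8S)-2-hydroperoxy-2,4,8-trimethyl-12-phenyldodecyl]-2-methyloxetane, both epimers (not isolated) | CC(C[C@H](C)CCC[C@@H](C)CCCCc1ccccc1)(OO)C[C@@]1(C)CCO1 | intermediate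
27 | 2-{(3S,5R)-5-[(2R,6S)-2,6-dimethyl-10-phenyldecyl]-3,5-dimethyl-1,2-dioxolan-3-yl}ethan-1-ol | C[C@@H](CCCCc1ccccc1)CCC[C@@H](C)C[C@]1(C)C[C@](C)(CCO)OO1 | intermediate
28 | 2-{(3R,5R)-5-[(2R,6S)-2,6-dimethyl-10-phenyldecyl]-3,5-dimethyl-1,2-dioxolan-3-yl}acetic acid (CNP0256758.1) | C[C@@H](CCCCc1ccccc1)CCC[C@@H](C)C[C@]1(C)C[C@](C)(CC(=O)O)OO1 | target

**Step count**
Total: 15 steps. Longest linear sequence: 14 steps (steps 1–9 and 11–15); step 10 is a one-step side branch.

**Steps most likely to fail**

Step 4. The first-formed thioenolate may close onto the remaining enethioate in a Michael ring closure to a cyclohexane. The second addition may also stall at the mono-adduct, and imperfect facial selectivity leaves meso material that cannot be removed downstream. The fallback sets out from 5 and returns at 9; it treats one acceptor at a time, so that no thioenolate ever has a Michael acceptor within reach. Wittig reaction of 5 with hex-5-enal gives S-ethyl (2E)-octa-2,7-dienethioate F1. The same Cu/Josiphos methylation gives S-ethyl (3R)-3-methyloct-7-enethioate F2. Cross-metathesis of the terminal alkene with S-ethyl prop-2-enethioate (second-generation Ru carbene catalyst) gives S,S-diethyl (2E,7R)-7-methylnon-2-enebis(thioate) F3. A second Cu/Josiphos methylation of F3 then gives 9.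

Step 11. Metalation may be misdirected (toward the CH2 side of the hydrazone or the benzylic position). Some attack may occur at the CH2OTs carbon instead of the epoxide, which would deliver the opposite configuration at C3 and erode its purity. Bromide may also open the epoxide. The fallback sets out from 15 and returns at 23; it replaces the alkenyl-metal/epoxide union by a cross-coupling and takes the C3 configuration from a reagent-controlled epoxidation. Kinetic enolisation of 15 (LDA, −78 °C) and trapping with PhNTf2 gives (4R,8S)-4,8-dimethyl-12-phenyldodec-1-en-2-yl trifluoromethanesulfonate F4. Stille coupling with 2-[(tributylstannyl)methyl]prop-2-en-1-ol (Pd(PPh3)4, LiCl, THF) gives (6R,10S)-6,10-dimethyl-2,4-dimethylidene-14-phenyltetradecan-1-ol F5. Sharpless epoxidation of the allylic alcohol with L-(+)-diethyl tartrate gives {(2S)-2-[(4R,8S)-4,8-dimethyl-2-methylidene-12-phenyldodecyl]oxiran-2-yl}methanol F6. LiAlH4 opens F6 at the epoxide CH2 to (2S,6R,10S)-2,6,10-trimethyl-4-methylidene-14-phenyltetradecane-1,2-diol F7. Selective tosylation of the primary hydroxyl gives 22, and K2CO3 in MeOH closes it to 23.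

Step 14. Under acid the oxetane may ionise at its tertiary carbon, so that the ring closure loses its inversion fidelity at C3. The tertiary hydroperoxide may undergo acid-induced cleavage, or the closure may be too slow to compete with decomposition. The fallback sets out from 15 and returns at 27; it builds the ring by a peroxycarbenium annulation, at the price of giving up control at C3 as well as C5. Ketalisation of 15 (HC(OMe)3, MeOH, cat acid) gives (4R,8S)-2,2-dimethoxy-4,8-dimethyl-12-phenyldodecane F8. Acetal exchange with ethereal H2O2 and a trace of acid gives (4R,8S)-2-hydroperoxy-2-methoxy-4,8-dimethyl-12-phenyldodecane F9. Silylation (Et3SiOTf, 2,6-lutidine) gives triethyl{[(4R,8S)-2-methoxy-4,8-dimethyl-12-phenyldodecan-2-yl]peroxy}silane F10. In parallel, 3-methylbut-3-en-1-ol is silylated to tert-butyl[(3-methylbut-3-en-1-yl)oxy]diphenylsilane F11. SnCl4 in CH2Cl2 at −78 °C ionises F10 to the peroxycarbenium ion, which adds to F11 and closes to tert-butyl(2-{(3S,5R)-5-[(2R,6S)-2,6-dimethyl-10-phenyldecyl]-3,5-dimethyl-1,2-dioxolan-3-yl}ethoxy)diphenylsilane F12 together with its ring stereoisomers. These have to be separated before TBAF gives 27.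

**Further compounds**
F1 | step 4 | S-ethyl (2E)-octa-2,7-dienethioate | CCSC(=O)/C=C/CCCC=C
F2 | step 4 | S-ethyl (3R)-3-methyloct-7-enethioate | CCSC(=O)C[C@H](C)CCCC=C
F3 | step 4 | S,S-diethyl (2E,7R)-7-methylnon-2-enebis(thioate) | CCSC(=O)C[C@H](C)CCC/C=C/C(=O)SCC
F4 | step 11 | (4R,8S)-4,8-dimethyl-12-phenyldodec-1-en-2-yl trifluoromethanesulfonate | C=C(OS(=O)(=O)C(F)(F)F)C[C@H](C)CCC[C@@H](C)CCCCc1ccccc1
F5 | step 11 | (6R,10S)-6,10-dimethyl-2,4-dimethylidene-14-phenyltetradecan-1-ol | C=C(CO)CC(=C)C[C@H](C)CCC[C@@H](C)CCCCc1ccccc1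
F6 | step 11 | {(2S)-2-[(4R,8S)-4,8-dimethyl-2-methylidene-12-phenyldodecyl]oxiran-2-yl}methanol | C=C(C[C@H](C)CCC[C@@H](C)CCCCc1ccccc1)C[C@]1(CO)CO1
F7 | step 11 | (2S,6R,10S)-2,6,10-trimethyl-4-methylidene-14-phenyltetradecane-1,2-diol | C=C(C[C@H](C)CCC[C@@H](C)CCCCc1ccccc1)C[C@](C)(O)CO
F8 | step 14 | (4R,8S)-2,2-dimethoxy-4,8-dimethyl-12-phenyldodecane | CC(OC)(OC)C[C@H](C)CCC[C@@H](C)CCCCc1ccccc1
F9 | step 14 | (4R,8S)-2-hydroperoxy-2-methoxy-4,8-dimethyl-12-phenyldodecane, both C2 epimers | CC(OC)(OO)C[C@H](C)CCC[C@@H](C)CCCCc1ccccc1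
F10 | step 14 | triethyl{[(4R,8S)-2-methoxy-4,8-dimethyl-12-phenyldodecan-2-yl]peroxy}silane, both C2 epimers | CC(OC)(OO[Si](CC)(CC)CC)C[C@H](C)CCC[C@@H](C)CCCCc1ccccc1
F11 | step 14 | tert-butyl[(3-methylbut-3-en-1-yl)oxy]diphenylsilane | CC(=C)CCO[Si](c1ccccc1)(c1ccccc1)C(C)(C)C
F12 | step 14 | tert-butyl(2-{(3S,5R)-5-[(2R,6S)-2,6-dimethyl-10-phenyldecyl]-3,5-dimethyl-1,2-dioxolan-3-yl}ethoxy)diphenylsilane | C[C@@H](CCCCc1ccccc1)CCC[C@@H](C)C[C@]1(C)C[C@](C)(CCO[Si](c2ccccc2)(c2ccccc2)C(C)(C)C)OO1
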